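**Plan**

1. Chromone numbering (O1, C2, C3, C4, C4a, C5–C8, C8a) is kept for these atoms in every intermediate. C2–C8a plus the pentadecyl group form one straight 24-carbon chain, oxygenated at C2, C4, C5 and C8a but not at C7; ring A (C4a, C5, C6, C7, C8, C8a) is that chain bent so that C4a meets its carboxyl terminus C8a.
2. Retrosynthetic cuts, in order: O1–C2 (4-pyranone ring), C4a–C8a (ring A), C4–C4a (chain junction), C2–C3 (acetate unit onto palmitate).
3. Forward: palmitoyl chloride and Meldrum's acid give a C2-ketalised 3-oxooctadecanoic Weinreb amide, which acylates lithiated 6-methyl-2H-pyran-2-one; the 2-pyranone stores C5–C8a as a cis-enoyl lactone.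
4. Ring A is made first, by Mg(OMe)2-induced opening of the 2-pyranone and Claisen closure of C4a onto C8a; the 4-pyranone ring follows by acid-catalysed attack of a phenol oxygen on C2 with loss of ethylene glycol.
5. The C2 ketone stays masked as a dioxolane through the benzannulation, so no aldol acceptor competes with the ester and C4a is the only doubly activated carbon.
6. The target has no stereocentre; the one geometric requirement, the cis C7=C8 bond of the opened chain, is inherited from the pyranone ring.

Key step: step 5

Assumption: 6-methyl-2H-pyran-2-one is treated as a catalogue compound that, like its 4-methoxy congener, is deprotonated at the methyl group by LiN(SiMe3)2 at −78 °C.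

**Step 1**
Reactants: 1 palmitoyl chloride; 2 Meldrum's acid (2,2-dimethyl-1,3-dioxane-4,6-dione)
Product: 3 5-(1-hydroxyhexadecylidene)-2,2-dimethyl-1,3-dioxane-4,6-dione (palmitoyl Meldrum's acid, enol form)
Conditions: pyridine (2 equiv), CH2Cl2, 0 °C to rt; dilute aq HCl wash; used crude
Reagents that add atoms: none
Why: C-acylation of Meldrum's acid by an acid chloride under pyridine is the standard way to append an acetate unit to an acyl group and forms the C2–C3 bond.

**Step 2**
Reactants: 3 palmitoyl Meldrum's acid
Product: 5 N-methoxy-N-methyl-3-oxooctadecanamide, via palmitoylketene 4 (not isolated)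
Conditions: MeNHOMe·HCl (1.2 equiv), Et3N (1.2 equiv), toluene, 85 °C
Reagents that add atoms: N,O-dimethylhydroxylamine hydrochloride, CNOC.Cl
Why: On heating, the acyl Meldrum's acid should lose acetone and CO2 by cycloreversion to acylketene 4, which is trapped by the hydroxylamine (aminolysis of an acyl Meldrum's acid to a β-keto amide).

**Step 3**
Reactants: 5 N-methoxy-N-methyl-3-oxooctadecanamide
Product: 6 N-methoxy-N-methyl-2-(2-pentadecyl-1,3-dioxolan-2-yl)acetamide
Conditions: ethylene glycol (5 equiv), TsOH·H2O (0.05 equiv), toluene, reflux, Dean–Stark trap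
Reagents that add atoms: ethylene glycol, OCCO
Why: Acid-catalysed ketalisation with azeotropic removal of water masks the C2 ketone as a base-stable dioxolane, so that C3 carries no β-dicarbonyl proton in the carbanion steps, and the Weinreb amide is inert to these conditions.

**Step 4**
Reactants: 7 6-methyl-2H-pyran-2-one; 6 N-methoxy-N-methyl-2-(2-pentadecyl-1,3-dioxolan-2-yl)acetamide
Product: 10 6-[2-oxo-3-(2-pentadecyl-1,3-dioxolan-2-yl)propyl]-2H-pyran-2-one, via pyranone methyllithium 8 (not isolated), via lithium hemiaminal chelate 9 (not isolated)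
Conditions: 7 (1.3 equiv), LiN(SiMe3)2 (1.3 equiv), THF, −78 °C; then 6, −78 to −40 °C; aq NH4Cl
Reagents that add atoms: none
Why: Lateral deprotonation of the 6-methyl group gives a delocalised dienolate that is acylated by the amide in a Weinreb ketone synthesis; chelate 9 holds the carbonyl as a tetrahedral adduct until work-up, so the acidic C4a protons of the product cannot quench the carbanion, and the dioxolane and lactone should survive the cold, non-nucleophilic base.

**Step 5**
Reactants: 10 6-[2-oxo-3-(2-pentadecyl-1,3-dioxolan-2-yl)propyl]-2H-pyran-2-one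
Product: 13 1-(2,6-dihydroxyphenyl)-2-(2-pentadecyl-1,3-dioxolan-2-yl)ethan-1-one, via ring-opened Z-enoate ester 11 (not isolated), via acylcyclohexenedione 12 (not isolated)
Conditions: Mg(OMe)2 (3 equiv), anhydrous MeOH, reflux, Ar; then cold dilute aq HCl to pH 4
Reagents that add atoms: none
Why: Proposed new method: methoxide should add to the lactone carbonyl C8a of 10 and open the ring to the magnesium-chelated C4/C5 diketonate of methyl ester 11, whose C7=C8 bond keeps the cis geometry of the pyranone; the chelated C4a carbanion then attacks the ester carbon in a Claisen (Dieckmann-type) condensation, methoxide leaves, and dienone 12 tautomerises to the resorcinol, an overall isomerisation. The closest known reaction type is the Mg(OMe)2-induced ring opening and Claisen recyclisation of 6-(2-oxoalkyl)-4-hydroxy-2-pyranones to acylphloroglucinols; here C7 carries no oxygen and the ring-derived cis enoate takes over the folding role. Ring A closes in a 6-exo-trig mode, the enolate carbon adding to the ester carbonyl. No stereocentre is formed. The step needs C-acylation at C4a to win over aldol, Michael and relactonisation pathways: with C2 held as the dioxolane there is no ketone for C6 to attack and C3 is not doubly activated, so C4a is the only stabilised carbanion, and the cis double bond keeps C8a within reach. Aromatisation should make the closure the thermodynamic sink even though ring opening and oxa-Michael side equilibria are reversible.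

**Step 6**
Reactants: 13 1-(2,6-dihydroxyphenyl)-2-(2-pentadecyl-1,3-dioxolan-2-yl)ethan-1-one
Product: 15 5-hydroxy-2-pentadecyl-4H-chromen-4-one, via hydroxyethoxy chromanone 14 (not isolated)
Conditions: TsOH·H2O (0.2 equiv), toluene, 100 °C
Reagents that add atoms: none
Why: Acid opens the dioxolane to an oxocarbenium ion at C2 that is captured by either of the two equivalent phenol oxygens, and elimination of ethylene glycol from mixed ketal 14 gives the chromone (the usual acid cyclisation of 1-(2-hydroxyaryl) 1,3-dicarbonyl equivalents), the other phenol remaining as the hydrogen-bonded 5-OH.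

**Compound list**

1 | palmitoyl chloride | CCCCCCCCCCCCCCCC(=O)Cl | starting material
2 | Meldrum's acid (2,2-dimethyl-1,3-dioxane-4,6-dione) | CC1(C)OC(=O)CC(=O)O1 | starting material
3 | 5-(1-hydroxyhexadecylidene)-2,2-dimethyl-1,3-dioxane-4,6-dione | CCCCCCCCCCCCCCCC(O)=C1C(=O)OC(C)(C)OC1=O | intermediate
4 | palmitoylketene (3-oxooctadec-1-en-1-one), formed in the flask | CCCCCCCCCCCCCCCC(=O)C=C=O | intermediate
5 | N-methoxy-N-methyl-3-oxooctadecanamide | CCCCCCCCCCCCCCCC(=O)CC(=O)N(C)OC | intermediate
6 | N-methoxy-N-methyl-2-(2-pentadecyl-1,3-dioxolan-2-yl)acetamide | CCCCCCCCCCCCCCCC1(CC(=O)N(C)OC)OCCO1 | intermediate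
7 | 6-methyl-2H-pyran-2-one | Cc1cccc(=O)o1 | starting material
8 | (2-oxo-2H-pyran-6-yl)methyllithium (delocalised lithium dienolate), formed in the flask | [Li]Cc1cccc(=O)o1 | intermediate
9 | lithium 1-[methoxy(methyl)amino]-1-[(2-oxo-2H-pyran-6-yl)methyl]-2-(2-pentadecyl-1,3-dioxolan-2-yl)ethanolate (Weinreb chelate), formed in the flask | [Li]OC(Cc1cccc(=O)o1)(CC2(CCCCCCCCCCCCCCC)OCCO2)N(C)OC | intermediate
10 | 6-[2-oxo-3-(2-pentadecyl-1,3-dioxolan-2-yl)propyl]-2H-pyran-2-one | O=c1cccc(CC(=O)CC2(CCCCCCCCCCCCCCC)OCCO2)o1 | intermediate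
11 | methyl (2Z)-5,7-dioxo-8-(2-pentadecyl-1,3-dioxolan-2-yl)oct-2-enoate (present as its magnesium diketonate), formed in the flask | COC(=O)/C=C\CC(=O)CC(=O)CC1(CCCCCCCCCCCCCCC)OCCO1 | intermediate
12 | 2-[(2-pentadecyl-1,3-dioxolan-2-yl)acetyl]cyclohex-4-ene-1,3-dione (present as its magnesium enolate), formed in the flask | O=C1C=CCC(=O)C1C(=O)CC2(CCCCCCCCCCCCCCC)OCCO2 | intermediate
13 | 1-(2,6-dihydroxyphenyl)-2-(2-pentadecyl-1,3-dioxolan-2-yl)ethan-1-one | O=C(CC1(CCCCCCCCCCCCCCC)OCCO1)c2c(O)cccc2O | intermediate
14 | 5-hydroxy-2-(2-hydroxyethoxy)-2-pentadecylchroman-4-one (racemic, transient), formed in the flask | CCCCCCCCCCCCCCCC1(OCCO)CC(=O)c2c(O)cccc2O1 | intermediate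
15 | 5-hydroxy-2-pentadecyl-4H-chromen-4-one | CCCCCCCCCCCCCCCc1cc(=O)c2c(O)cccc2o1 | target

**Step count**

Total step count: 6. Longest linear sequence: 6 steps (from 1 and 2 to 15); pyranone 7 enters at step 4.

**Steps most likely to fail**

Step 5. The lactone of the deprotonated, electron-rich pyranone may resist attack by methoxide. The opened enoate may lose its cis geometry by deconjugation and reconjugation, or be held up in oxa-Michael adducts, before the Claisen closure takes place. The fallback uses known chemistry and buys ring A instead of building it; it sets out from 1. Commercial 2',6'-dihydroxyacetophenone (CC(=O)c1c(O)cccc1O) is converted with LiN(SiMe3)2 (4 equiv) in THF at −78 °C into its trilithium salt. Its ketone enolate carbon is acylated by 1 (direct Baker–Venkataraman-type C-acylation) to give, after acidification, 1-(2,6-dihydroxyphenyl)octadecane-1,3-dione F1. Diketone F1 is cyclodehydrated with TsOH·H2O in toluene at 100 °C, and the route is rejoined at 15.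

Step 4. The lithiated pyranone may condense with itself or with unmetalated 7, or proton transfer from amide 6 may take the place of acylation. The fallback builds the pyranone ring last on the finished chain instead of metalating a preformed pyranone; it sets out from 6.
- iBu2AlH in THF at −78 °C reduces the Weinreb amide to 2-(2-pentadecyl-1,3-dioxolan-2-yl)acetaldehyde F2.
- Barbier propargylation (propargyl bromide, C#CCBr, Zn dust, THF/aq NH4Cl) gives racemic 1-(2-pentadecyl-1,3-dioxolan-2-yl)pent-4-yn-2-ol F3.
- Sonogashira coupling with methyl (Z)-3-iodoacrylate (COC(=O)/C=C\I; Pd(PPh3)2Cl2, CuI, Et3N) gives methyl (2Z)-7-hydroxy-8-(2-pentadecyl-1,3-dioxolan-2-yl)oct-2-en-4-ynoate F4.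
- LiOH in THF/H2O gives (2Z)-7-hydroxy-8-(2-pentadecyl-1,3-dioxolan-2-yl)oct-2-en-4-ynoic acid F5.
- ZnBr2-catalysed 6-endo-dig lactonisation in THF gives 6-[2-hydroxy-3-(2-pentadecyl-1,3-dioxolan-2-yl)propyl]-2H-pyran-2-one F6.
- Dess–Martin oxidation of F6 in NaHCO3-buffered CH2Cl2 rejoins the route at 10.

Step 3. Ketalisation of the hydrogen-bonded β-keto amide may stall, and prolonged heating with acid and glycol may cleave the β-keto amide by retro-Claisen alcoholysis. The fallback ketalises an ester and makes the amide afterwards; it sets out from 3. Refluxing methanol converts 3 into methyl 3-oxooctadecanoate F7. Ethylene glycol with TsOH·H2O in toluene under Dean–Stark conditions gives methyl 2-(2-pentadecyl-1,3-dioxolan-2-yl)acetate F8. MeNHOMe·HCl and iPrMgCl in THF at −20 °C convert the ester into the Weinreb amide, rejoining the route at 6.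

**Further compounds**

F1 | step 5 | 1-(2,6-dihydroxyphenyl)octadecane-1,3-dione | CCCCCCCCCCCCCCCC(=O)CC(=O)c1c(O)cccc1O
F2 | step 4 | 2-(2-pentadecyl-1,3-dioxolan-2-yl)acetaldehyde | CCCCCCCCCCCCCCCC1(CC=O)OCCO1
F3 | step 4 | 1-(2-pentadecyl-1,3-dioxolan-2-yl)pent-4-yn-2-ol (racemic) | CCCCCCCCCCCCCCCC1(CC(O)CC#C)OCCO1
F4 | step 4 | methyl (2Z)-7-hydroxy-8-(2-pentadecyl-1,3-dioxolan-2-yl)oct-2-en-4-ynoate (racemic) | COC(=O)/C=C\C#CCC(O)CC1(CCCCCCCCCCCCCCC)OCCO1
F5 | step 4 | (2Z)-7-hydroxy-8-(2-pentadecyl-1,3-dioxolan-2-yl)oct-2-en-4-ynoic acid (racemic) | OC(=O)/C=C\C#CCC(O)CC1(CCCCCCCCCCCCCCC)OCCO1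
F6 | step 4 | 6-[2-hydroxy-3-(2-pentadecyl-1,3-dioxolan-2-yl)propyl]-2H-pyran-2-one (racemic) | O=c1cccc(CC(O)CC2(CCCCCCCCCCCCCCC)OCCO2)o1
F7 | step 3 | methyl 3-oxooctadecanoate | CCCCCCCCCCCCCCCC(=O)CC(=O)OC
F8 | step 3 | methyl 2-(2-pentadecyl-1,3-dioxolan-2-yl)acetate | CCCCCCCCCCCCCCCC1(CC(=O)OC)OCCO1
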